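# Total synthesis proposal for Pestalone H (21)

## Analysis of the target

Pestalone H (21) is a benzophenone. Ring A (C1–C6) and ring B (C1'–C6') are joined through one ketone carbon, C7, and there is no further ring. Ring A is hexasubstituted (C1–C7, C2–OMe, C3–Br, C4–CH3, C5–Cl, C6–OH). Ring B is pentasubstituted (C1'–C7, C2'–CHO, C3'–OH, C4'–H, C5'–OH, C6'–prenyl). The molecule has no stereocentre, its only alkene carries two identical methyl groups, and no axis is specified, so the task is one of connectivity, regiochemistry and chemoselectivity.

The hardest bonds lie around C7. Its carbonyl group is flanked by four ortho substituents (C2–OMe, C6–OH, C2'–CHO, C6'–prenyl), so any union of two finished rings must join two doubly ortho-blocked carbons. Ring A is pseudo-symmetric: C3 and C5 differ only in the neighbouring OMe or OH, yet must carry Br and Cl respectively.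

The sensitive groups limit the late chemistry:
- the o-aroylbenzaldehyde isomerises to a 3-arylphthalide under bases and nucleophiles;
- the o-prenylphenol closes to a chroman in strong acid;
- the prenyl alkene does not survive halogenating agents or peracids;
- the C3–Br bond rules out late aryl-metal or palladium(0) chemistry.

The feature that invites the chosen move is the pattern of ring B. C7 sits on C1', meta to both hydroxyl groups, and the formyl group sits on C2', ortho and para to them. Read this way, C3'–C4'–C5'–C6' (O, H, O, prenyl) is the four-carbon backbone of a γ-prenylated acetoacetate. C1'–C2', with one carbonyl group on each carbon, is an acetylene dicarbonyl unit, which is the retron of a Diels–Alder benzannulation.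

## Retrosynthetic reasoning

**21 ⇒ 20.** The last step only frees C6–OH from its methoxymethyl ether. This group is kept to the end because a free C6–OH would add to the activated alkyne of the key-step precursor. It is also the group that directs the metalation by which the formyl carbon (later C7) enters ring A.

**20 ⇒ 17 + 7 (key disconnection).** The bonds C1'–C6' and C2'–C3' are cut, so ring B disappears altogether.
- What remains is keto ynal 17, which is ring A plus a linear four-carbon chain C7–C1'≡C2'–CHO, and the acyclic bis(silyloxy)diene 7.
- The cut is made here and not at C7 because the crowding around C7 exists only once ring B is aromatic. In 17, C1' is an sp carbon without neighbours.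
- The gain is that one operation closes ring B, places all five of its substituents, and brings the prenyl group in on a carbon chain. No halogenation or metalation ever meets the alkene.
- The forward reaction has to bond the nucleophilic terminus of 7 to the alkyne carbon that bears the aroyl group. It has to react at C≡C and not at C=O, and it has to aromatise by loss of the methoxy group at C3' together with H at C6'.

**17 ⇒ 16 ⇒ 13 + 14.** The C7–C1' bond is cut at the stage where it is an aldehyde–acetylide bond. Aldehyde 13 takes up the dilithio derivative 15 of propargyl alcohol 14. Both hydroxyl groups of diol 16 are propargylic, so one oxidation raises C7 and the terminal carbon to the ketone and aldehyde levels together.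

**13 ⇒ 12.** The C3–Br bond is cut last on ring A. In 12 only one aromatic C–H is left, so the bromination has no choice of position. Bromine is also absent when butyllithium is used.

**12 ⇒ 10 (through 11).** The C1–CHO bond is made by directed ortho metalation. C1 lies between the two oxygen substituents of 10, where both direct. The second position ortho to the acetal oxygen is blocked by chlorine.

**10 ⇒ 9 ⇒ 8.** Acetal formation on the phenol follows the C5–Cl disconnection. The pseudo-symmetry of ring A is broken in the starting material: commercial 3-methoxy-5-methylphenol 8 already holds one OH and one OMe. The chlorine is delivered ortho to the free OH (and para to OMe), which fixes Cl next to OH and leaves the carbon next to OMe for bromine.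

**7 ⇒ 5 ⇒ 4 ⇒ 1 + 2.** The diene is the doubly silylated enol form of β-keto ester 4. The C–C bond between the γ-carbon and the prenyl CH2 is cut. It is formed by alkylation of dianion 3 of methyl acetoacetate 1 with prenyl bromide 2.

## Alternatives that were turned down

**Alternative 1:** (the textbook route) cut C7–C1' between two finished rings.
- Forward key step: bromine–lithium exchange on the hexasubstituted ring B bromide A1, addition to aldehyde 13 to give benzhydrol A2, then oxidation and unmasking.
- The new bond would join a carbanion flanked by an acetal and a prenyl group to a carbonyl group flanked by OMe and OMOM, so the addition is slow.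
- A slow addition gives the aryllithium time to exchange with the C3–Br bond of 13, which scrambles the halogen. The reversed polarity (ring A as the metal) fails for the same reason.
- A1 needs its own linear sequence of aromatic substitutions with several regiochemical decisions, and three further protecting groups. The route becomes longer, and no single step simplifies the problem.

**Alternative 2:** cut C7–C1 and make it by an O→C acyl shift.
- Forward key step: Fries rearrangement (Lewis acid, photochemical or anionic) of aryl ester A3, in which the oxygen on C6 of ring A carries the ring B acyl group.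
- The step forms the same kind of bond as Alternative 1 and still requires the complete hexasubstituted ring B.
- Lewis acids would attack the prenyl group and the acetals.
- Irradiation threatens the C–Br bond and the light-sensitive o-acylbenzaldehyde unit.
- The anionic variant needs a carbanion between two oxygens of a bromoarene, followed by a four-membered transition state at a doubly ortho-substituted ester. Risk is added and no steps are saved.

**Alternative 3:** (biomimetic) connect the formyl carbon to C6 and cleave oxidatively.
- Forward key step: Baeyer–Villiger oxidation of anthraquinone A4 to the seven-membered lactone A5, hydrolysis to keto acid A6, then reduction of the acid to the aldehyde.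
- Anthraquinone carbonyl groups are poor Baeyer–Villiger substrates. The reagent would have to choose one of two carbonyl groups and one of two aryl migrations.
- Peracids epoxidise the prenyl group first.
- A6 would then need an acid-to-aldehyde reduction beside a ketone.
- A4 carries ten substituents on a tricycle and is harder to make than 21 itself.

Key step: step 10

Assumption: the SMILES of 21 holds no stereocentre, no stereodefined double bond and no fixed axis, so 21 is treated as achiral and nothing has to be set. The stereocentres of 16 and 18 and the double-bond geometry of 5–7 are transient and left undefined.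

## Route

Step 1
Reactants: 1 methyl acetoacetate; 2 prenyl bromide (1-bromo-3-methylbut-2-ene)
Product: 4 methyl 7-methyl-3-oxooct-6-enoate, via acetoacetate dianion 3 (not isolated)
Conditions: NaH (1.1 equiv), THF, 0 °C; n-BuLi (1.05 equiv), 0 °C; 2 (1.0 equiv), 0 °C → rt; 1 M HCl quench
Reagents that add atoms: none
Why: γ-Alkylation of a β-keto ester dianion; the more basic terminal carbanion attacks the primary allylic bromide in an SN2 reaction, so the prenyl group ends up on the carbon that becomes C6'. No stereocentre is formed.

Step 2
Reactants: 4 methyl 7-methyl-3-oxooct-6-enoate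
Product: 5 methyl 7-methyl-3-(trimethylsilyloxy)octa-2,6-dienoate (E/Z mixture)
Conditions: TMSCl (1.5 equiv), Et3N (1.5 equiv), hexane, rt; filtration, concentration
Reagents that add atoms: chlorotrimethylsilane, C[Si](C)(C)Cl
Why: O-Silylation of the readily enolised β-keto ester under soft enolisation, the standard first stage on the way to 1,3-bis(silyloxy)dienes. The isolated trisubstituted alkene is inert.

Step 3
Reactants: 5 methyl 7-methyl-3-(trimethylsilyloxy)octa-2,6-dienoate
Product: 7 1-methoxy-7-methyl-1,3-bis(trimethylsilyloxy)octa-1,3,6-triene, via lithium dienolate 6 (not isolated)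
Conditions: LDA (1.1 equiv, commercial solution), THF, –78 °C; TMSCl (1.3 equiv), –78 → 0 °C; hexane, filtration under argon, concentration; stored cold under argon
Reagents that add atoms: chlorotrimethylsilane, C[Si](C)(C)Cl
Why: Kinetic γ-deprotonation of the vinylogous ester and O-silylation of the ester dienolate, the standard second stage. The γ-CH2 group is the only acidic site, and the diene geometry is irrelevant because all four diene carbons end up in an arene.

Step 4
Reactants: 8 3-methoxy-5-methylphenol
Product: 9 2-chloro-5-methoxy-3-methylphenol
Conditions: SO2Cl2 (1.0 equiv), 2,2,6,6-tetramethylpiperidine (5 mol %), toluene, 0 °C → rt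
Reagents that add atoms: sulfuryl chloride, O=S(=O)(Cl)Cl
Why: Amine-catalysed ortho-selective chlorination of a phenol; the N-chloro amine formed in the flask is held by the phenolic OH and delivers chlorine to an ortho carbon. Of the two ortho carbons, the one next to the methyl group is also para to OMe, so both donors reinforce each other there, whereas the carbon between the two oxygens has no para donor.

Step 5
Reactants: 9 2-chloro-5-methoxy-3-methylphenol
Product: 10 2-chloro-5-methoxy-1-(methoxymethoxy)-3-methylbenzene
Conditions: MOMCl (1.3 equiv), i-Pr2NEt (1.5 equiv), CH2Cl2, 0 °C → rt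
Reagents that add atoms: chloromethyl methyl ether, COCCl
Why: Williamson-type acetal formation on an acidic o-chlorophenol. The MOM group serves as the metalation director in step 6 and as the phenol protecting group up to step 11.

Step 6
Reactants: 10 2-chloro-5-methoxy-1-(methoxymethoxy)-3-methylbenzene
Product: 12 3-chloro-6-methoxy-2-(methoxymethoxy)-4-methylbenzaldehyde, via aryllithium 11 (not isolated)
Conditions: n-BuLi (1.1 equiv), THF, 0 °C; DMF (2 equiv), 0 °C → rt; H2O
Reagents that add atoms: N,N-dimethylformamide, CN(C)C=O
Why: Directed ortho metalation at the carbon between OMOM and OMe, where both groups cooperate, followed by formylation. The other position ortho to OMOM is occupied by chlorine, which lies meta to the lithiated carbon, so no aryne can form, and chlorine–lithium exchange is slow.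

Step 7
Reactants: 12 3-chloro-6-methoxy-2-(methoxymethoxy)-4-methylbenzaldehyde
Product: 13 3-bromo-5-chloro-2-methoxy-6-(methoxymethoxy)-4-methylbenzaldehyde
Conditions: NBS (1.05 equiv), MeCN, 0 °C → rt, in the dark
Reagents that add atoms: N-bromosuccinimide, O=C1CCC(=O)N1Br
Why: Electrophilic aromatic bromination at the only remaining C–H, which is ortho to OMe, para to OMOM and meta to CHO, so there is no regiochemical choice. Polar solvent and darkness suppress benzylic radical bromination, and no strong acid is formed that could cleave the MOM ether.

Step 8
Reactants: 13 3-bromo-5-chloro-2-methoxy-6-(methoxymethoxy)-4-methylbenzaldehyde; 14 propargyl alcohol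
Product: 16 1-[3-bromo-5-chloro-2-methoxy-6-(methoxymethoxy)-4-methylphenyl]but-2-yne-1,4-diol (racemic), via dilithiated propargyl alcohol 15 (not isolated)
Conditions: 14 (1.5 equiv), n-BuLi (2.9 equiv), THF, –78 → 0 °C; 13, –78 → –20 °C; H2O
Reagents that add atoms: none
Why: 1,2-Addition of a lithium acetylide to an aldehyde; the slim sp nucleophile reaches the doubly ortho-substituted carbonyl group without strain. Acetylides do not exchange with aryl bromides, and butyllithium is kept in deficit. The new stereocentre is racemic and is erased in step 9.

Step 9
Reactants: 16 1-[3-bromo-5-chloro-2-methoxy-6-(methoxymethoxy)-4-methylphenyl]but-2-yne-1,4-diol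
Product: 17 4-[3-bromo-5-chloro-2-methoxy-6-(methoxymethoxy)-4-methylphenyl]-4-oxobut-2-ynal
Conditions: activated MnO2 (25 equiv), CH2Cl2, rt; filtration through Celite, solvent exchange to toluene below rt; used at once
Reagents that add atoms: none
Why: Both hydroxyl groups are propargylic (the secondary one is also benzylic), the alcohol class that manganese dioxide oxidises. One operation therefore sets the ketone and the aldehyde. The neutral heterogeneous conditions and filtration work-up keep water, acids and nucleophiles away from the doubly activated alkyne.

Step 10
Reactants: 17 4-[3-bromo-5-chloro-2-methoxy-6-(methoxymethoxy)-4-methylphenyl]-4-oxobut-2-ynal; 7 1-methoxy-7-methyl-1,3-bis(trimethylsilyloxy)octa-1,3,6-triene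
Product: 20 2-[3-bromo-5-chloro-2-methoxy-6-(methoxymethoxy)-4-methylbenzoyl]-4,6-dihydroxy-3-(3-methylbut-2-en-1-yl)benzaldehyde, via cycloadduct 18 (not isolated), via bis-silyl arene 19 (not isolated)
Conditions: 7 (1.5 equiv) added slowly to 17, toluene, –40 °C → rt; then 0.5 M aq. HCl (cat.), THF, 0 °C
Reagents that add atoms: none
Why: Normal-electron-demand Diels–Alder benzannulation of a 1-methoxy-1,3-bis(silyloxy)diene with an acetylenic carbonyl dienophile, a known route to resorcinols; with partners this polarised it may run stepwise (Mukaiyama–Michael addition, then ring closure), which leads to the same product. Ring B is closed in the [4+2] mode: C4 of 7 (future C6', prenyl-bearing) bonds to the alkyne carbon that carries the aroyl group (C1'), and C1 of 7 (future C3') bonds to the one that carries the formyl group (C2'), giving 1,4-cyclohexadiene 18. In 18 the C6'–H is vinylogously acidified by the formyl group and C3' is a mixed ketal, so 1,4-elimination of methanol gives arene 19, and dilute acid then removes the two aryl silyl ethers. The two sp3 centres of 18 (C3', C6') form without control and are erased on aromatisation, so no stereocontrolling element is needed. The step needs orientation: the largest HOMO coefficient of 7 lies on C4, and this carbon must meet the alkyne carbon β to the formyl group and not the one β to the ketone. Two features of 17 favour this and point the same way: the formyl group is the stronger and sterically free π-acceptor, so the charge built up in the first bond formation is taken up as a formyl allenolate, and the fully substituted ketene acetal terminus C1 of 7 is paired with the alkyne carbon next to the small formyl group while the less substituted C4 is paired with the carbon next to the bulky aroyl group. The step also needs C≡C over C=O selectivity, which the absence of any Lewis acid should secure, since hetero-Diels–Alder and aldol-type additions of silyloxydienes to aldehydes depend on such activation. The MOM ether, aryl bromide, aryl chloride and prenyl alkene are inert under these neutral low-temperature conditions, and the acidic work-up avoids the base-induced isomerisation of the keto aldehyde.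

Step 11
Reactants: 20 2-[3-bromo-5-chloro-2-methoxy-6-(methoxymethoxy)-4-methylbenzoyl]-4,6-dihydroxy-3-(3-methylbut-2-en-1-yl)benzaldehyde
Product: 21 Pestalone H, 2-(3-bromo-5-chloro-6-hydroxy-2-methoxy-4-methylbenzoyl)-4,6-dihydroxy-3-(3-methylbut-2-en-1-yl)benzaldehyde
Conditions: 2 M aq. HCl (cat.), THF/i-PrOH, 40 °C
Reagents that add atoms: none
Why: Acid hydrolysis of an aryl methoxymethyl acetal, the usual last step for prenylated polyphenols; dilute acid at mild temperature should leave the o-prenylphenol open. No base or nucleophile is present that could trigger the phthalide isomerisation, and the freed C6–OH is stabilised by a hydrogen bond to C7=O.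

## Compound list

1 | methyl acetoacetate | COC(=O)CC(C)=O | starting material
2 | prenyl bromide (1-bromo-3-methylbut-2-ene) | CC(C)=CCBr | starting material
3 | lithium sodium dianion of methyl acetoacetate (not isolated) | C=C([O-])C=C([O-])OC.[Li+].[Na+] | intermediate
4 | methyl 7-methyl-3-oxooct-6-enoate | COC(=O)CC(=O)CCC=C(C)C | intermediate
5 | methyl 7-methyl-3-(trimethylsilyloxy)octa-2,6-dienoate (E/Z mixture) | COC(=O)C=C(CCC=C(C)C)O[Si](C)(C)C | intermediate
6 | lithium dienolate of 5 (not isolated) | COC(O[Li])=CC(O[Si](C)(C)C)=CCC=C(C)C | intermediate
7 | 1-methoxy-7-methyl-1,3-bis(trimethylsilyloxy)octa-1,3,6-triene (geometry undefined) | COC(O[Si](C)(C)C)=CC(O[Si](C)(C)C)=CCC=C(C)C | intermediate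
8 | 3-methoxy-5-methylphenol | COc1cc(C)cc(O)c1 | starting material
9 | 2-chloro-5-methoxy-3-methylphenol | COc1cc(C)c(Cl)c(O)c1 | intermediate
10 | 2-chloro-5-methoxy-1-(methoxymethoxy)-3-methylbenzene | COCOc1cc(OC)cc(C)c1Cl | intermediate
11 | [3-chloro-6-methoxy-2-(methoxymethoxy)-4-methylphenyl]lithium (not isolated) | COCOc1c([Li])c(OC)cc(C)c1Cl | intermediate
12 | 3-chloro-6-methoxy-2-(methoxymethoxy)-4-methylbenzaldehyde | COCOc1c(Cl)c(C)cc(OC)c1C=O | intermediate
13 | 3-bromo-5-chloro-2-methoxy-6-(methoxymethoxy)-4-methylbenzaldehyde | COCOc1c(Cl)c(C)c(Br)c(OC)c1C=O | intermediate
14 | propargyl alcohol | C#CCO | starting material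
15 | dilithiated propargyl alcohol (not isolated) | [Li]C#CCO[Li] | intermediate
16 | 1-[3-bromo-5-chloro-2-methoxy-6-(methoxymethoxy)-4-methylphenyl]but-2-yne-1,4-diol (racemic) | COCOc1c(Cl)c(C)c(Br)c(OC)c1C(O)C#CCO | intermediate
17 | 4-[3-bromo-5-chloro-2-methoxy-6-(methoxymethoxy)-4-methylphenyl]-4-oxobut-2-ynal | COCOc1c(Cl)c(C)c(Br)c(OC)c1C(=O)C#CC=O | intermediate
18 | Diels–Alder adduct, 2-aroyl-6-methoxy-3-prenyl-4,6-bis(trimethylsilyloxy)cyclohexa-1,4-diene-1-carbaldehyde (mixture of stereoisomers, not isolated) | COCOc1c(Cl)c(C)c(Br)c(OC)c1C(=O)C1=C(C=O)C(OC)(O[Si](C)(C)C)C=C(O[Si](C)(C)C)C1CC=C(C)C | intermediate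
19 | 3',5'-bis(trimethylsilyl) ether of 20 (not isolated) | COCOc1c(Cl)c(C)c(Br)c(OC)c1C(=O)c1c(C=O)c(O[Si](C)(C)C)cc(O[Si](C)(C)C)c1CC=C(C)C | intermediate
20 | 2-[3-bromo-5-chloro-2-methoxy-6-(methoxymethoxy)-4-methylbenzoyl]-4,6-dihydroxy-3-(3-methylbut-2-en-1-yl)benzaldehyde | COCOc1c(Cl)c(C)c(Br)c(OC)c1C(=O)c1c(C=O)c(O)cc(O)c1CC=C(C)C | intermediate
21 | Pestalone H | COc1c(Br)c(C)c(Cl)c(O)c1C(=O)c1c(C=O)c(O)cc(O)c1CC=C(C)C | target

## Step count and least certain steps

Total: 11 steps (3 to diene 7, 6 to keto ynal 17, 2 after the union). Longest linear sequence: 8 steps (steps 4–11, from 8).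

**Step 10 (key step).**
- The orientation of the cycloaddition may be eroded or reversed, because both alkyne carbons of 17 carry a carbonyl acceptor and the difference between formyl and aroyl is one of degree.
- Aldol-type addition of the ketene acetal to the formyl group and oligomerisation of 17 could also consume material.
- Fallback (sets out from 16, returns at 20): the ketone is taken out of play during the cycloaddition. Oxidation of only the primary alcohol of 16 (TEMPO/PhI(OAc)2, which discriminates against the hindered secondary carbinol) should give the racemic hydroxy ynal F1. In F1 the formyl group is the only acceptor, so the orientation is no longer in question.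
- Cycloaddition of F1 with 7 and the same acidic work-up should give the benzhydrol aldehyde F2. Oxidation of its secondary alcohol with Dess–Martin periodinane leads to 20.
- The price is one more step and a late oxidation that must outrun lactol closure. The formyl group of F2 is a hydrogen-bonded vinylogous acid and should therefore have little tendency to form the lactol.

**Step 9.**
- The doubly activated alkyne may suffer hydration, conjugate addition or oligomerisation during the oxidation or the solvent exchange. The hindered secondary alcohol may also be oxidised too slowly on the solid reagent.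
- Fallback (sets out from 13, returns at 17): the aldehyde is carried in masked form. Addition of lithiated 3,3-diethoxyprop-1-yne to 13 should give the propargylic alcohol acetal F3. Oxidation of the single alcohol with Dess–Martin periodinane gives the storable ynone acetal F4.
- Mild acetal cleavage of F4 (LiBF4, wet MeCN) releases 17 only just before step 10.

**Step 4.**
- Uncatalysed background chlorination para to the hydroxyl group, attack between the two oxygens, or double chlorination may lower the positional selectivity on this very electron-rich ring.
- Fallback (sets out from 8, returns at 9): the control element is changed from reagent delivery to substrate electronics. Acetylation of 8 (Ac2O, pyridine) gives the aryl acetate F5, in which OMe is the only strong donor.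
- Chlorination of F5 (NCS, MeCN) should then go para to OMe and give the chloro acetate F6. Methanolysis (cat. K2CO3, MeOH) returns 9.

**Step 11.**
- Brønsted acid may close the o-prenylphenol to a chroman or add to the alkene before the acetal is fully cleaved.
- Fallback (sets out from 20, returns at 21): Brønsted acid is left out, and the acetal is exchanged for a silyl ether. TMSOTf/2,2'-bipyridyl in CH2Cl2 at 0 °C should convert the aromatic MOM ether, through a bipyridinium acetal salt, and the two free phenols into the tris(trimethylsilyl) ether F7. Water at neutral pH hydrolyses F7 to 21.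

## Further compounds

F1 | step 10 | 4-[3-bromo-5-chloro-2-methoxy-6-(methoxymethoxy)-4-methylphenyl]-4-hydroxybut-2-ynal (racemic) | COCOc1c(Cl)c(C)c(Br)c(OC)c1C(O)C#CC=O
F2 | step 10 | 2-{[3-bromo-5-chloro-2-methoxy-6-(methoxymethoxy)-4-methylphenyl](hydroxy)methyl}-4,6-dihydroxy-3-(3-methylbut-2-en-1-yl)benzaldehyde (racemic) | COCOc1c(Cl)c(C)c(Br)c(OC)c1C(O)c1c(C=O)c(O)cc(O)c1CC=C(C)C
F3 | step 9 | 1-[3-bromo-5-chloro-2-methoxy-6-(methoxymethoxy)-4-methylphenyl]-4,4-diethoxybut-2-yn-1-ol (racemic) | CCOC(OCC)C#CC(O)c1c(OC)c(Br)c(C)c(Cl)c1OCOC
F4 | step 9 | 1-[3-bromo-5-chloro-2-methoxy-6-(methoxymethoxy)-4-methylphenyl]-4,4-diethoxybut-2-yn-1-one | CCOC(OCC)C#CC(=O)c1c(OC)c(Br)c(C)c(Cl)c1OCOC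
F5 | step 4 | 3-methoxy-5-methylphenyl acetate | COc1cc(C)cc(OC(C)=O)c1
F6 | step 4 | 2-chloro-5-methoxy-3-methylphenyl acetate | COc1cc(C)c(Cl)c(OC(C)=O)c1
F7 | step 11 | tris(trimethylsilyl) ether of Pestalone H | COc1c(Br)c(C)c(Cl)c(O[Si](C)(C)C)c1C(=O)c1c(C=O)c(O[Si](C)(C)C)cc(O[Si](C)(C)C)c1CC=C(C)C
A1 | alternative 1 | 2-bromo-1-(dimethoxymethyl)-4,6-bis(methoxymethoxy)-3-(3-methylbut-2-en-1-yl)benzene | COC(OC)c1c(Br)c(CC=C(C)C)c(OCOC)cc1OCOC
A2 | alternative 1 | [3-bromo-5-chloro-2-methoxy-6-(methoxymethoxy)-4-methylphenyl][2-(dimethoxymethyl)-3,5-bis(methoxymethoxy)-6-(3-methylbut-2-en-1-yl)phenyl]methanol (racemic) | COCOc1c(Cl)c(C)c(Br)c(OC)c1C(O)c1c(C(OC)OC)c(OCOC)cc(OCOC)c1CC=C(C)C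
A3 | alternative 2 | 4-bromo-2-chloro-5-methoxy-3-methylphenyl 2-(dimethoxymethyl)-3,5-bis(methoxymethoxy)-6-(3-methylbut-2-en-1-yl)benzoate | COc1cc(OC(=O)c2c(C(OC)OC)c(OCOC)cc(OCOC)c2CC=C(C)C)c(Cl)c(C)c1Br
A4 | alternative 3 | 2-bromo-4-chloro-5,7-dihydroxy-1-methoxy-3-methyl-8-(3-methylbut-2-en-1-yl)anthracene-9,10-dione | COc1c(Br)c(C)c(Cl)c2C(=O)c3c(O)cc(O)c(CC=C(C)C)c3C(=O)c12
A5 | alternative 3 | seven-membered lactone (dibenzo[b,e]oxepine-6,11-dione) from oxygen insertion between C10 and C4a of A4 | COc1c(Br)c(C)c(Cl)c2OC(=O)c3c(O)cc(O)c(CC=C(C)C)c3C(=O)c12
A6 | alternative 3 | 2-(3-bromo-5-chloro-6-hydroxy-2-methoxy-4-methylbenzoyl)-4,6-dihydroxy-3-(3-methylbut-2-en-1-yl)benzoic acid | COc1c(Br)c(C)c(Cl)c(O)c1C(=O)c1c(C(=O)O)c(O)cc(O)c1CC=C(C)C
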